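3 questions stood before the meeting, set out here with the flasks and the earlier runs.

common to all: initiator 7.6 mM

| flask | free monomer | remark | time |
|---|---|---|---|
| ochre | 0.34 M (fed, over 3.0 s) | run made earlier; the fed solution adds 0.20 times the starting volume |  |
| violet | 0.99 M (fed, over 3.0 s) | run made earlier; the fed solution adds 0.20 times the starting volume |  |
| Tuesday's | 0.38 M (fed, over 3.0 s) | the fed solution adds 0.20 times the starting volume | 2.0 min |
| Sunday's | 1.2 M (fed, over 3.0 s) | the fed solution adds 0.20 times the starting volume | 2.0 min |

| run | time / s | monomer in chains / % | free monomer / % |
|---|---|---|---|
| ochre | 10.0 | 6.3 | 91.4 |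
| ochre | 12.0 | 7.6 | 92.0 |
| ochre | 20.0 | 11.2 | 89.6 |
| ochre | 30.0 | 11.8 | 89.4 |
| ochre | 50.0 | 15.7 | 85.8 |
| ochre | 60.0 | 15.0 | 86.8 |
| violet | 10.0 | 11.6 | 87.2 |
| violet | 20.0 | 16.3 | 82.4 |
| violet | 30.0 | 20.4 | 81.1 |
| violet | 40.0 | 21.0 | 78.7 |
| violet | 50.0 | 21.0 | 77.1 |
| violet | 60.0 | 24.1 | 77.1 |

(scatter of a reading: 1 percentage point)

- charges are per starting volume, the dose included; the dosed solution carries all of it
- the average divides the monomer in chains by the number of chains begun, living and dead together
- steps under discussion: free monomer + initiator -> living end + monomer in chains; free monomer + living end -> monomer in chains + living end; 2 living end -> dead end; monomer in chains + living end -> free monomer + living end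
- the earlier runs do not show the number of chains; that part of a forecast is a guess

* which of the two ends with the longer chains by the average number of monomer units in a chain (chains begun, living or dead) ("neither" if they lie within 10%) (Tuesday's / Sunday's / neither)
* average number of monomer units in a chain (chains begun, living or dead) at the end, Tuesday's
* average number of monomer units in a chain (chains begun, living or dead) at the end, Sunday's

The analyst reported that both earlier runs flatten: after 60.0 s the ochre run had 15.0% of its charge in chains and the violet run 24.1%. She added that neither run shows the number of chains, so any count of them must be a guess.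

I, taking the minutes, proposed counting each charged initiator as one chain begun, with any unspent initiator as a small correction to that count. Tuesday's then has 50.0 and Sunday's 158 as its charge ratio, the free monomer charged per initiator charged. Both charges are per starting volume, so the feed volume cancels, and the average length is the fraction in chains times this ratio.

For the fraction, I assumed that the rise from 30.0 s to 60.0 s repeats once more by 2.0 min. That gives 18.2% from the ochre run for Tuesday's and 27.8% from the violet run for Sunday's, though Sunday's charge is larger than violet's. My lengths were therefore 9.10 and 43.9.

The forecast named Sunday's as longer, with 12 (range 9 to 30) for Tuesday's and 47 (38 to 85) for Sunday's. Its author held that “Initiator is probably mostly consumed by 2 min” and took about 6 mM of chains for Tuesday's, so its Tuesday figure stands higher than mine.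

The flask gives Sunday's, with 9.37 for Tuesday's and 45.5 for Sunday's.

    free monomer + initiator → living end + monomer in chains (k = 4.20 M⁻¹ s⁻¹)
    free monomer + living end → monomer in chains + living end, rate k2*[living end]*[free monomer] (k = 7.60 M⁻¹ s⁻¹)
    2 living end → dead end (k = 35.0 M⁻¹ s⁻¹)
    monomer in chains + living end → free monomer + living end, rate k4*[living end] as long as [monomer in chains] is above zero (k = 1.20 s⁻¹)

The forecast's Tuesday figure is 1.28 times the result. At 2.00 min Tuesday's holds 18.7% in chains and its initiator stands at 0%, so the charge ratio of 50.0 gives 9.35. The neighbouring flask is Sunday's read at 5.0 min, with the same charges. Its initiator stands at 0% and 34.0% of its monomer is in chains, so the ratio of 158 gives 53.7, and that flask's simulated average length is 53.7.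

The runs stem from a simulated flask for substances that don't exist, noise included.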